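The theta flask has turned a smaller share of its charge by 19 min than the eta flask, 58.2% against 63.0%. A first-order flask would show equal shares.

| flask | starting material | product | time |
|---|---|---|---|
| eta | 0.800 M |  |  |
| theta | 1.20 M |  |  |
| delta | 0.800 M | 0.240 M |  |
| gamma | 0.400 M |  | 19 min |

| run | time / min | [product] / M |
|---|---|---|
| eta run | 2.7 | 0.031 |
| eta run | 5.4 | 0.085 |
| eta run | 8.1 | 0.183 |
| eta run | 11 | 0.262 |
| eta run | 14 | 0.353 |
| eta run | 16 | 0.422 |
| eta run | 19 | 0.504 |
| theta run | 2.7 | 0.036 |
| theta run | 5.4 | 0.135 |
| theta run | 8.1 | 0.245 |
| theta run | 11 | 0.364 |
| theta run | 14 | 0.509 |
| theta run | 16 | 0.594 |
| theta run | 19 | 0.699 |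
| delta run | 2.7 | 0.275 |
| delta run | 5.4 | 0.329 |
| delta run | 8.1 | 0.414 |
| delta run | 11 | 0.509 |
| delta run | 14 | 0.589 |
| delta run | 16 | 0.647 |
| delta run | 19 | 0.737 |

(readings scatter by 0.01 M)

- reaction order in [starting material] at the outset, round the charge of the eta run, defined at two percent of the starting material turned into product (one fixed amount of product, the same in the runs compared)
- product in the gamma run at 19 min, as a share of the starting material charged
- which of these the readings show (the substrate is lost by itself / nothing beyond the main steps / two substrates go astray together / the product binds the substrate / the substrate pairs with itself)

- Overall: starting material -> product.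
- Constant volume, constant temperature.
- Bound and free are read together.
- An order is taken over about fifteen percent of the charge, up and down.

One number holds that shortfall: the charge exponent, the power of the charge that product at a fixed time follows. It is an apparent order over the whole run. Theta against eta gives 0.807. An exponent below one means the share falls as the charge rises, so this reckoning puts the gamma flask at 72.0% of its charge.

Is one number enough? Read at 14 min, the exponent is 0.903, but a scatter of 0.01 M on each reading moves that figure by about 0.0850, so the gap from the value at 19 min shows no drift with time. It is also read well past the two-percent point, since the first eta reading is already 3.88% of the charge. The delta flask has made 62.1% of its charge by 19 min, close to the eta flask. This reckoning therefore sets product binding aside. The exponent does not separate starting material pairing with itself from two substrates going astray together, so pairing is taken here as a choice, not a finding.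

The forecast gives an order of 0.83, 68% for gamma, and the substrate pairs with itself, holding that “Added product therefore neither speeds nor slows the reaction”. Its gamma share stands below the one reckoned here.

The simulation gives an order of 0.44, 65.0% for gamma, and the substrate pairs with itself. The steps are:

    starting material ⇌ intermediate (0.1338 min⁻¹, 0.009540 min⁻¹)
    intermediate → product (0.1302 min⁻¹)
    2 starting material ⇌ idle substrate dimer, settled at all times (0.5700 L mol⁻¹)

At the two-percent point the theta flask runs at 1.2 times the eta rate, on 1.50 times the charge. The gamma share lies under the share reckoned with one exponent. Between the gamma and eta charges the exponent reads 0.956, above the 0.807 between eta and theta.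

All runs come from a simulation for an exercise; noise was put on by code.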